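**Retrosynthetic overview**

1. The butenolide is made last: its ring O–C7 bond and its C8=C17 double bond come from (7S)-α-chloro ketone 21 and 2-(diethoxyphosphoryl)propanoic acid 22 in one carboxylate SN2 / intramolecular Horner–Wadsworth–Emmons operation.
2. Enabling feature: in the ten-membered ring C7 is both α to the C8 carbonyl and allylic to the C5=C6 olefin (a doubly activated SN2 carbon), and the C8 carbonyl lies next to it, so the ester carbanion closes a five-membered ring on the C7–C8 edge.
3. Ten-membered ring: ring-closing metathesis at C5=C6 of a diene whose arms come from a 3-methylbut-3-enyl Grignard addition and CBS reduction at C2 and from an Ipc-controlled chloroallylboration at C8, which sets C7.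
4. Cyclohexene from (S)-carvone: double α′-alkylation (C1), epoxidation / Wharton transposition / Eschenmoser–Claisen (C10 and the C11=C12 olefin), Criegee degradation of the isopropenyl group to the C14 acetate.
5. Ring order: cyclohexene (chiral pool), then ten-membered carbocycle, then butenolide.

Key step: step 18

Remark on locants: briarane numbering of the target is used. C1 is the quaternary ring-fusion carbon, C2 carries the propionate, C5=C6 is the ring olefin, C7 is the lactone O–CH, C8 the butenolide β-carbon, C10 the ring-fusion CH, C11=C12 the cyclohexene olefin, C14 carries the acetate, C17 is the butenolide α-carbon. β is the face of the six-membered ring that carries the C1 methyl; α is the opposite face. The target is (1S,2S,5Z,7R,10S,14S).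

Assumption: acid 22 is used as the racemate (its stereocentre becomes sp2 C17), and the facial sense of the Ipc2B reagents is taken from the Brown allylation model (reagent from (+)-Ipc2BOMe attacks the Re face of an unbranched aliphatic aldehyde).

**Route**

Step 1
Reactants: 1 (S)-(+)-carvone
Product: 2 trans-6-(hydroxymethyl)carvone
Conditions: LDA, THF, −78 °C; CH2O (gas, from cracked paraformaldehyde), −78 °C; aq NH4Cl
Reagents that add atoms: formaldehyde C=O
Why: Kinetic α′-deprotonation of the enone and aldol addition to monomeric formaldehyde should give the hydroxymethyl ketone with the new bond anti to the isopropenyl group, a centre that is re-formed in step 3 so its ratio does not matter.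

Step 2
Reactants: 2 trans-6-(hydroxymethyl)carvone
Product: 3 silyl ether
Conditions: TBSCl, imidazole, DMF, 0 °C to rt
Reagents that add atoms: tert-butyldimethylsilyl chloride CC(C)(C)[Si](C)(C)Cl
Why: Routine imidazole-mediated silylation of the primary alcohol masks the β-hydroxy ketone before the second enolate alkylation.

Step 3
Reactants: 3 silyl ether
Product: 4 quaternary enone
Conditions: LDA, THF, −78 °C; MeI, DMPU, −78 to −20 °C
Reagents that add atoms: iodomethane CI
Why: α′-Enolate alkylation of a 6-substituted carvone, in which iodomethane should approach the planar enolate anti to the adjacent isopropenyl group, sets the quaternary carbon (future C1) with methyl trans and CH2OTBS cis to the isopropenyl group (future C14 oxygen).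

Step 4
Reactants: 4 quaternary enone
Product: 5 epoxy ketone
Conditions: 30% H2O2, NaOH (cat.), MeOH, 0 °C
Reagents that add atoms: hydrogen peroxide OO
Why: Weitz–Scheffer nucleophilic epoxidation touches only the enone olefin, and in carvone-type enones hydroperoxide adds to the β-carbon anti to the isopropenyl-bearing carbon, so the oxirane should form on the β face.

Step 5
Reactants: 5 epoxy ketone
Product: 7 epoxy ketone acetate, via methoxy hydroperoxide 6 (not isolated)
Conditions: O3, CH2Cl2/MeOH, −78 °C; then Ac2O, Et3N, DMAP (cat.), CH2Cl2, 0 to 40 °C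
Reagents that add atoms: ozone [O-][O+]=O; methanol CO
Why: Ozonolysis of the only remaining olefin in methanol followed by Criegee rearrangement of the peracetate moves the ring carbon to oxygen with retention, so the isopropenyl group becomes the C14 acetate of the target (its acetyl carbons are the old isopropenyl carbons) while the non-enolisable epoxy ketone is untouched.

Step 6
Reactants: 7 epoxy ketone acetate
Product: 8 allylic alcohol
Conditions: N2H4·H2O, AcOH (cat.), MeOH, 0 °C to rt
Reagents that add atoms: none
Why: Wharton transposition, in which the epoxy hydrazone fragments with loss of nitrogen, should move the oxygen to C12 with its C–O bond untouched (β-OH) and the double bond to C10=C11.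

Step 7
Reactants: 8 allylic alcohol
Product: 9 Claisen amide
Conditions: MeC(OMe)2NMe2, xylene, 140 °C
Reagents that add atoms: N,N-dimethylacetamide dimethyl acetal COC(C)(OC)N(C)C
Why: Eschenmoser–Claisen rearrangement of the ketene N,O-acetal formed at the C12 hydroxyl is suprafacial, so the CH2CONMe2 arm should be delivered to C10 on the β face (H-10 α, trans to the C1 CH2OTBS arm) while the olefin returns to C11=C12.

Step 8
Reactants: 9 Claisen amide
Product: 10 primary alcohol
Conditions: HF·pyridine, pyridine/THF, 0 °C to rt
Reagents that add atoms: none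
Why: Fluoride cleavage of a primary TBS ether under mildly acidic buffered conditions should spare the acetate and avoid base-promoted 1,3-acetyl migration.

Step 9
Reactants: 10 primary alcohol
Product: 11 C2 aldehyde
Conditions: Dess–Martin periodinane, CH2Cl2, 0 °C to rt
Reagents that add atoms: none
Why: Dess–Martin oxidation of the neopentyl primary alcohol gives a non-enolisable aldehyde and leaves acetate, amide and olefin alone.

Step 10
Reactants: 11 C2 aldehyde; 12 4-bromo-2-methylbut-1-ene
Product: 13 C2 carbinol
Conditions: 12, Mg, THF; then 11, THF, −78 °C; sat. NH4Cl at −78 °C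
Reagents that add atoms: none
Why: Grignard addition at low temperature is chemoselective for the aldehyde over the secondary acetate and the tertiary amide, and the uncontrolled C2 configuration is erased in step 11 while the cold quench should prevent acyl transfer to the new alkoxide.

Step 11
Reactants: 13 C2 carbinol
Product: 14 C2 ketone
Conditions: Dess–Martin periodinane, CH2Cl2, rt
Reagents that add atoms: none
Why: Dess–Martin oxidation converges both C2 epimers on one ketone without touching the olefins.

Step 12
Reactants: 14 C2 ketone
Product: 15 (2S)-alcohol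
Conditions: (R)-2-methyl-CBS-oxazaborolidine, catecholborane, toluene, −78 to −40 °C
Reagents that add atoms: none
Why: Corey–Bakshi–Shibata reduction of a ketone flanked by a quaternary (large) and a methylene (small) carbon is the best case for oxazaborolidine control, and the (R)-catalyst should give the (2S)-carbinol while catecholborane at low temperature leaves alkenes, acetate and amide alone.

Step 13
Reactants: 15 (2S)-alcohol
Product: 16 (2S)-propionate
Conditions: (EtCO)2O, Et3N, DMAP, CH2Cl2, rt
Reagents that add atoms: propionic anhydride CCC(=O)OC(=O)CC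
Why: DMAP-catalysed acylation of the hindered secondary alcohol installs the C2 propionate and should outrun 1,3-acetate migration.

Step 14
Reactants: 16 (2S)-propionate
Product: 17 C8 aldehyde
Conditions: Cp2Zr(H)Cl, THF, rt, short reaction time; wet silica gel
Reagents that add atoms: none
Why: Schwartz reagent reduces tertiary amides to aldehydes through a zirconated hemiaminal within minutes, which should be faster than hydrozirconation of the 1,1-disubstituted and trisubstituted olefins and does not touch the two esters.

Step 15
Reactants: 17 C8 aldehyde; 18 allyl chloride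
Product: 19 syn chlorohydrin diene
Conditions: 18, LiN(c-C6H11)2, (+)-Ipc2BOMe, Et2O/THF, −95 °C; BF3·OEt2; then 17, −95 °C; ethanolamine work-up
Reagents that add atoms: none
Why: Oehlschlager–Brown chloroallylboration with the (Z)-γ-chloroallylborane proceeds through a chair Zimmerman–Traxler transition state to the syn chlorohydrin, and the isopinocampheyl groups should direct attack to the Re face of the aldehyde so that C7 is (S) (C8, also S, is oxidised later).

Step 16
Reactants: 19 syn chlorohydrin diene
Product: 20 bicyclic chlorohydrin
Conditions: Hoveyda–Grubbs II (10 mol%), toluene (1 mM), 80 °C, argon sparge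
Reagents that add atoms: none
Why: Ring-closing metathesis of a monosubstituted with a 1,1-disubstituted olefin at high dilution should close the ten-membered ring, helped by the quaternary C1 and precedented for the same 6/10-fused ring system, and should give the Z trisubstituted olefin as the less strained cyclodecene isomer.

Step 17
Reactants: 20 bicyclic chlorohydrin
Product: 21 α-chloro ketone
Conditions: Dess–Martin periodinane, pyridine, CH2Cl2, 0 °C; used directly
Reagents that add atoms: none
Why: Buffered Dess–Martin oxidation of the β-chloro alcohol should give the α-chloro ketone under non-basic conditions that do not epimerise C7.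

Step 18
Reactants: 21 α-chloro ketone; 22 2-(diethoxyphosphoryl)propanoic acid
Product: 24 CNP0112230.1, via phosphonate ester 23 (not isolated)
Conditions: 22 (1.5 equiv), Cs2CO3 (3 equiv), DMF, 0 to 40 °C
Reagents that add atoms: none
Why: Cesium carbonate turns 22 into its cesium carboxylate, which displaces the C7 chloride of 21 by SN2 with inversion to give ester 23; the remaining carbonate then deprotonates the phosphonate, whose carbanion adds to the neighbouring C8 ketone and eliminates diethyl phosphate to form the tetrasubstituted C8=C17 bond. The closest known reactions are the esterification of α-halo ketones with phosphonoacetic acids followed by intramolecular Horner–Wadsworth–Emmons closure to butenolides, here run as one charge. The butenolide ring closes by 5-exo-trig attack of the carbanion on the C8 carbonyl followed by syn-elimination, and the ring fixes the olefin geometry. The only new stereocentre, C7, is controlled by the inversion: the (7S)-chloride set by the borane in step 15 should give the (7R)-lactone carbon. The step needs SN2 rather than SN2′ (C5, the γ-carbon, is fully substituted), displacement faster than enolisation toward C7 or Favorskii contraction (weakly basic carboxylate and carbonate, doubly activated carbon), and olefination at C8 only (it is the sole ketone).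

**Compound list**

1 | (S)-(+)-carvone, (5S)-2-methyl-5-(prop-1-en-2-yl)cyclohex-2-en-1-one | CC1=CC[C@@H](CC1=O)C(C)=C | starting material
2 | trans-6-(hydroxymethyl)carvone (CH2OH trans to isopropenyl) | CC1=CC[C@H](C(C)=C)[C@@H](CO)C1=O | intermediate
3 | TBS ether of 2 | CC1=CC[C@H](C(C)=C)[C@@H](CO[Si](C)(C)C(C)(C)C)C1=O | intermediate
4 | 6-methyl-6-(TBS-oxymethyl)carvone, methyl trans and CH2OTBS cis to isopropenyl | CC1=CC[C@H](C(C)=C)[C@](C)(CO[Si](C)(C)C(C)(C)C)C1=O | intermediate
5 | 2,3-epoxide of 4, oxirane trans to isopropenyl (β) | C[C@]12O[C@H]1C[C@H](C(C)=C)[C@](C)(CO[Si](C)(C)C(C)(C)C)C2=O | intermediate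
6 | α-methoxy hydroperoxide from ozonolysis of 5 (hemiperketal carbon unassigned) | C[C@]12O[C@H]1C[C@H](C(C)(OC)OO)[C@](C)(CO[Si](C)(C)C(C)(C)C)C2=O | intermediate
7 | epoxy ketone acetate: C14 α-OAc, C11–C12 β-oxirane, C10 ketone, C1 β-Me and α-CH2OTBS | C[C@]12O[C@H]1C[C@H](OC(C)=O)[C@](C)(CO[Si](C)(C)C(C)(C)C)C2=O | intermediate
8 | allylic alcohol: C12 β-OH, C10=C11, C14 α-OAc, C1 β-Me and α-CH2OTBS | CC1=C[C@@](C)(CO[Si](C)(C)C(C)(C)C)[C@@H](OC(C)=O)C[C@@H]1O | intermediate
9 | Claisen amide: C10 β-CH2CONMe2, C11=C12, C14 α-OAc, C1 β-Me and α-CH2OTBS | CC1=CC[C@H](OC(C)=O)[C@](C)(CO[Si](C)(C)C(C)(C)C)[C@H]1CC(=O)N(C)C | intermediate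
10 | primary alcohol (C2 hydroxymethyl) | CC1=CC[C@H](OC(C)=O)[C@](C)(CO)[C@H]1CC(=O)N(C)C | intermediate
11 | C2 aldehyde | CC1=CC[C@H](OC(C)=O)[C@](C)(C=O)[C@H]1CC(=O)N(C)C | intermediate
12 | 4-bromo-2-methylbut-1-ene | C=C(C)CCBr | starting material
13 | C2 carbinol with 3-methylbut-3-enyl chain (both C2 epimers) | CC1=CC[C@H](OC(C)=O)[C@](C)(C(O)CCC(C)=C)[C@H]1CC(=O)N(C)C | intermediate
14 | C2 ketone | CC1=CC[C@H](OC(C)=O)[C@](C)(C(=O)CCC(C)=C)[C@H]1CC(=O)N(C)C | intermediate
15 | (2S)-alcohol | CC1=CC[C@H](OC(C)=O)[C@](C)([C@@H](O)CCC(C)=C)[C@H]1CC(=O)N(C)C | intermediate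
16 | (2S)-propionate | CC1=CC[C@H](OC(C)=O)[C@](C)([C@@H](OC(=O)CC)CCC(C)=C)[C@H]1CC(=O)N(C)C | intermediate
17 | C8 aldehyde (2S-propionate, 14-acetate) | CC1=CC[C@H](OC(C)=O)[C@](C)([C@@H](OC(=O)CC)CCC(C)=C)[C@H]1CC=O | intermediate
18 | allyl chloride (3-chloroprop-1-ene) | C=CCCl | starting material
19 | (7S,8S)-syn chlorohydrin diene | CC1=CC[C@H](OC(C)=O)[C@](C)([C@@H](OC(=O)CC)CCC(C)=C)[C@H]1C[C@H](O)[C@@H](Cl)C=C | intermediate
20 | bicyclo[8.4.0] chlorohydrin: (5Z)-olefin, (7S)-Cl, (8S)-OH | CCC(=O)O[C@H]1CC/C(C)=C\[C@H](Cl)[C@@H](O)C[C@H]2C(C)=CC[C@H](OC(C)=O)[C@]12C | intermediate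
21 | (7S)-α-chloro C8 ketone | CCC(=O)O[C@H]1CC/C(C)=C\[C@H](Cl)C(=O)C[C@H]2C(C)=CC[C@H](OC(C)=O)[C@]12C | intermediate
22 | 2-(diethoxyphosphoryl)propanoic acid (racemic) | CCOP(=O)(OCC)C(C)C(=O)O | starting material
23 | (7R)-7-O-[2-(diethoxyphosphoryl)propanoyl] C8 ketone (phosphonate carbon unassigned) | CCC(=O)O[C@H]1CC/C(C)=C\[C@@H](OC(=O)C(C)P(=O)(OCC)OCC)C(=O)C[C@H]2C(C)=CC[C@H](OC(C)=O)[C@]12C | intermediate
24 | CNP0112230.1, (1S,2S,5Z,7R,10S,14S) | CCC(=O)O[C@H]1CC/C(C)=C\[C@H]2OC(=O)C(C)=C2C[C@H]2C(C)=CC[C@H](OC(C)=O)[C@]12C | target

**Step count**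

Total: 18 steps. Longest linear sequence: 18 steps, from (S)-carvone 1.

**Steps most likely to fail**

Step 16 (ring-closing metathesis). Closure to a strained ten-membered ring with a trisubstituted olefin may lose to intermolecular metathesis, or the ruthenium alkylidene at the allylic chloride may fail to engage the 1,1-disubstituted olefin. The fallback changes the substrate class by adding a temporary ring rather than changing the catalyst. It sets out from 19: sodium hydride in THF at 0 °C closes the syn chlorohydrin to the cis-vinyl epoxide F1 with inversion at C7, which holds C6 and C9 syn on a rigid three-membered ring and removes the free hydroxyl and the allylic C–Cl bond. Metathesis of F1 (Hoveyda–Grubbs II, toluene, 80 °C, high dilution) should then give the bicyclic epoxide F2. Opening of the vinyl oxirane at the allylic carbon C7 with chloride (LiCl, Amberlyst 15, MeCN, −20 °C) inverts C7 a second time and comes back to the route at 20.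

Step 18 (key step). Configuration at C7 may be lost before displacement (enolisation toward the doubly activated α-carbon, or chloride exchange), the α-chloro ketone may undergo Favorskii contraction, or the γ-position of the product may epimerise under carbonate. The fallback forms the C7–O bond by acylation with retention instead of substitution. It sets out from 17: Brown alkoxyallylboration with (Z)-γ-(methoxymethoxy)allyl-diisopinocampheylborane (from allyl methoxymethyl ether, s-BuLi, (−)-Ipc2BOMe, BF3·OEt2) should give the (7R,8R)-syn diol monoether F3. Ring-closing metathesis as in step 16 gives the bicyclic alcohol F4, Dess–Martin oxidation gives the α-alkoxy ketone F5, and Me2BBr in CH2Cl2 at −78 °C removes the MOM group to give the (7R)-acyloin F6. Esterification of F6 with 22 (EDC, DMAP, CH2Cl2) comes back to the route at 23, now isolated, and Masamune–Roush conditions (LiCl, DBU, MeCN, 0 °C) close it to 24.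

Step 6 (Wharton transposition). Hydrazone formation at a ketone flanked by two fully substituted carbons may be too slow, so that hydrazinolysis of the acetate or azine formation competes. The fallback replaces the hydrazone by a carbon radical. It sets out from 7: NaBH4 in MeOH at 0 °C reduces the ketone to the epoxy alcohol F7 (either C10 epimer serves). Thiocarbonyldiimidazole with DMAP in 1,2-dichloroethane at 60 °C gives the imidazolide F8. Bu3SnH and AIBN in toluene at 80 °C generate the C10 radical, which opens the oxirane to the C12 alkoxy radical and, after hydrogen transfer, comes back to the route at 8.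

**Further compounds**

F1 | step 16 | acyclic cis-vinyl epoxide (C7–C8 oxirane, C7 inverted relative to 19) | CC1=CC[C@H](OC(C)=O)[C@](C)([C@@H](OC(=O)CC)CCC(C)=C)[C@H]1C[C@@H]2O[C@@H]2C=C
F2 | step 16 | bicyclic (5Z)-olefin with cis C7–C8 oxirane | CCC(=O)O[C@H]1CC/C(C)=C\[C@H]3O[C@H]3C[C@H]2C(C)=CC[C@H](OC(C)=O)[C@]12C
F3 | step 18 | (7R,8R)-syn 8-hydroxy-7-(methoxymethoxy) diene | CC1=CC[C@H](OC(C)=O)[C@](C)([C@@H](OC(=O)CC)CCC(C)=C)[C@H]1C[C@@H](O)[C@H](OCOC)C=C
F4 | step 18 | bicyclic (5Z)-olefin, (7R)-OMOM, (8R)-OH | CCC(=O)O[C@H]1CC/C(C)=C\[C@@H](OCOC)[C@H](O)C[C@H]2C(C)=CC[C@H](OC(C)=O)[C@]12C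
F5 | step 18 | (7R)-7-(methoxymethoxy) C8 ketone | CCC(=O)O[C@H]1CC/C(C)=C\[C@@H](OCOC)C(=O)C[C@H]2C(C)=CC[C@H](OC(C)=O)[C@]12C
F6 | step 18 | (7R)-7-hydroxy C8 ketone (acyloin) | CCC(=O)O[C@H]1CC/C(C)=C\[C@@H](O)C(=O)C[C@H]2C(C)=CC[C@H](OC(C)=O)[C@]12C
F7 | step 6 | epoxy alcohol from reduction of 7 (C10 epimers) | C[C@]12O[C@H]1C[C@H](OC(C)=O)[C@](C)(CO[Si](C)(C)C(C)(C)C)C2O
F8 | step 6 | O-(imidazol-1-ylthiocarbonyl) derivative of F7 | C[C@]12O[C@H]1C[C@H](OC(C)=O)[C@](C)(CO[Si](C)(C)C(C)(C)C)C2OC(=S)n3ccnc3
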